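Readings and results are simulated on assumed constants; noise was put on by code.

The amounts in two of these flasks allow a clean comparison: south-west and west differ in free catalyst alone, so at equal product they hold equal starting material and equal coupling partner.

| setting | south-west | north | west | south |
|---|---|---|---|---|
| starting material | 100 mM | 150 mM | 100 mM | 200 mM |
| coupling partner | 150 mM | 150 mM | 150 mM | 150 mM |
| free catalyst | 3.00 mM | 3.00 mM | 9.00 mM | 1.50 mM |
| time |  |  |  | 7.7 h |

| run | time / h | [product] / mM |
|---|---|---|
| south-west run | 0.28 | 1.7 |
| south-west run | 0.84 | 6.3 |
| south-west run | 1.6 | 11.5 |
| south-west run | 2.5 | 18.1 |
| south-west run | 3.6 | 26.3 |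
| south-west run | 4.9 | 35.6 |
| south-west run | 6.2 | 44.1 |
| south-west run | 7.7 | 53.1 |
| north run | 0.28 | 2.1 |
| north run | 0.84 | 6.7 |
| north run | 1.6 | 13.1 |
| north run | 2.5 | 22.2 |
| north run | 3.6 | 32.0 |
| north run | 4.9 | 44.3 |
| north run | 6.2 | 55.9 |
| north run | 7.7 | 68.8 |
| west run | 0.28 | 6.6 |
| west run | 0.84 | 17.4 |
| west run | 1.6 | 32.5 |
| west run | 2.5 | 46.6 |
| west run | 3.6 | 61.1 |
| west run | 4.9 | 72.8 |
| west run | 6.2 | 81.6 |
| west run | 7.7 | 87.8 |

(standard deviation of a reading: 0.3 mM)

- order of the initial rate in [starting material], near the charge of the south-west run, the rate being that where two percent of its starting material are product (one fixed amount of product, the same in the runs compared)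
- order of the initial rate in [free catalyst], near the charge of the south-west run, the rate being that where two percent of its starting material are product
- product in the south run at 7.7 h, as a share of the starting material charged

- Overall: starting material + coupling partner -> product, with free catalyst as catalyst.
- Constant volume, constant temperature.
- Bound and free are read together.
- "The second partner" is coupling partner.
- An order is taken over about fifteen percent of the charge, up and down.

I read the south-west and west tables against each other. The charges put 3.00 times as much free catalyst in west as in south-west, and I took that as the catalyst factor between these flasks. Then I went down to the rows around 44.4 mM of product. South-west climbed from 35.6 mM to 53.1 mM at 6.25 mM h⁻¹, and west, over a nearly matching stretch from 32.5 mM to 61.1 mM, at 14.3 mM h⁻¹.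

That ratio is 2.29, smaller than the factor in the charges, so part of the rate seemed not to scale with catalyst. Splitting the south-west rate into a scaling part and a constant part gave a constant part of 2.23 mM h⁻¹. I suspected product feeding its own formation (autocatalysis).

So I defined the feedback time τ as the product present divided by that rate, the time in which this product makes as much again: 19.9 h, a reading at about 55.7 mM of starting material and 106 mM of coupling partner. I assumed that τ varies inversely with the product of those two amounts. At the south-west charge this gives 7.81 h, and at the south charge 3.91 h. The 7.7 h asked of south therefore holds 1.97 feedback times, more than the 0.986 of south-west.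

The forecast, which saw of south-west that “the run is almost straight”, gave orders of 0.3 in starting material and 0.95 in free catalyst, and 19% for south. From my count I would have gone above that share, though I had no figure of my own.

The simulation gave orders of 0.32 and 1.1, and 25.8% for south.

    free catalyst + starting material ⇌ catalyst-substrate complex, settled at all times (20.80 M⁻¹)
    catalyst-substrate complex + coupling partner ⇌ ternary complex, settled at all times (1.800 M⁻¹)
    ternary complex → product + free catalyst (17.24 h⁻¹)
    free catalyst + impurity → spent catalyst
    starting material + coupling partner + product → 2 product (9.036 M⁻² h⁻¹)

South stands above the forecast through the step in which product turns starting material and coupling partner into more product: without that step, the south run gives 11.7% instead of 25.8%. Measured by my reading of τ, which scales 19.9 h to 7.81 h at the south-west charge, west took 2.71 h to turn half of its starting material, an estimated 0.347 feedback times, against an estimated 0.918 in south-west's 7.17 h, and its lead in time was 2.65.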